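**Remark on the chemistry:** target 16 has no stereocentre. The carbinol carbon made in step 2 is carried as the racemate through 4, 8, 9, 10 and 11 and becomes a CH2 group in step 7. Ring A is numbered C1 (CH2OH), C2 (H), C3 (Br), C4 (OH), C5 (OH), C6 (CH2–aryl) throughout.

## The problem

Target 16 is a diarylmethane whose ring A is a pentasubstituted benzene: C1 carries CH2OH, C2 is the only CH, C3 carries bromine, C4 and C5 carry the catechol hydroxyls, and C6 carries the methylene that leads to ring B, a 3-bromo-4-hydroxyphenyl group. There is no ring fusion and no stereocentre, so the difficulty is purely regiochemical: five different substituents must stand in one fixed order, and substitution on a preformed catechol would not reliably tell C2 from C3 or place the benzyl group at C6. Since nothing stereochemical needs control, a stereocentre may appear in intermediates as a racemate, provided it is erased before the end. The fragile groups are three: the catechol (oxidized in basic, aerated media); the C1 hydroxymethyl group, which stands para to the C4 hydroxyl and so ionizes to a quinone methide under acid, to be etherified or reduced; and the two aryl bromides, which exclude hydrogenolysis, aryllithium chemistry and zerovalent palladium late in the route. Methyl ethers on the phenols are therefore unattractive, because their cleavage would not spare the benzylic alcohol; a silyl ether on ring B and a late arrival of the C4 oxygen suit the molecule better. The enabling feature is that the C1–CH2–O and C6–CH2–aryl arms are the two halves of a 3-aryl-1,3-dihydroisobenzofuran cut at its diarylmethyl C–O bond, with the C5 hydroxyl beside the fusion carbon C6. That is the pattern a gold-catalysed cycloisomerization of a furfuryl propargyl ether delivers: the furan oxygen moves to C5, furan C4 with its bromine becomes C3, furan C3 becomes the lone CH at C2, and the former furan C5 becomes C4, the single free position ortho to the new phenol.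

## Retrosynthesis

**16 from 15.** The only bond cut is the O–Si bond on ring B. A silyl ether is preferred to a methyl or benzyl ether because fluoride spares the bromides, the catechol and the benzylic alcohol. The triisopropylsilyl group is chosen over a smaller one because it must outlast an alkoxide (step 5) and aqueous hydroxide (step 9). The forward reaction must be a buffered desilylation that never builds up phenoxide.

**15 from 13, and 13 from 12.** The C4–O bond is traced back to a C4 formyl group (through formate 14), and the C4–CHO bond is then cut to give phenol 12. In 12 the C5 hydroxyl has one free ortho position, C4, so a phenoxide-directed formylation has no choice of site. Direct electrophilic oxygenation would favour the para position C2, and directed lithiation is excluded by the bromines. Precursor 12 lacks one oxygen and is a simple mono-phenol. The forward pair is a magnesium-mediated ortho-formylation followed by a Dakin oxidation.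

**12 from 11.** The benzylic carbon of the CH2–aryl arm is reconnected to the oxygen of the CH2OH arm, giving phthalan 11. The cut is placed here and not after the catechol stage for a reason of selectivity: in 11 the primary benzylic C–O bond is meta to the only hydroxyl of a brominated ring, so only the diarylmethyl C–O bond can ionize. Once the C4 hydroxyl is present it is para to that primary carbon and invites over-reduction. The forward reaction is an ionic hydrogenation, which also erases the stereocentre.

**11 from 8 (key disconnection).** Ring A bonds C6–C1 and C5–C4 and the C5–O bond are cut, and the furan C–O bond is restored, which gives furan-yne 8. All six carbons of ring A then come from a furan (C1 to C4) and a terminal alkyne (C6 and C5), and the bromine arrives on the furan. A Diels–Alder reaction of the same furan would need an activated alkyne and would leave the oxygen on the other carbon. The forward reaction, which passes through oxepine 9 and arene oxide 10, needs a mild π-acid that does not ionize the benzylic propargylic ether.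

**8 from 4 and 7.** The furfuryl C–O bond of the ether is cut. The other C–O bond lies at a benzylic propargylic carbon, where displacement would run through a cation and give allenes; displacement at a primary furfuryl bromide by the alkoxide of 4 is the cleaner choice. Both halves are small and bear one bromine each.

**4 from 2 and 3; 2 from 1; 7 from 6; 6 from 5.** The alkyne–carbinol C–C bond is cut to aldehyde 2 and acetylide 3, and 2 is the silyl ether of commercial phenol 1. Bromide 7 comes from alcohol 6, the reduction product of commercial aldehyde 5. These are routine functional-group operations on bought materials.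

## Roads not taken

**Alternative 1:** Ring A is cut at C3–C4 and C5–C6. The two oxygenated carbons come from the dimethoxy ketene silyl acetal A3, and C3, C2, C1 and C6 from the 3-bromo-2-pyrone A2, which already bears the ester and the ring B benzyl group. In the forward step A3 adds across the pyrone diene in an inverse-demand cycloaddition; the bridged lactone then decarboxylates and sheds its silyloxy group to give benzoate A1.
- Merits: ring A appears with both oxygens, the bromine and both carbon arms in one step. In this respect it is better than the chosen plan, which needs two further steps (8 and 9) to add the C4 oxygen.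
- Weak points: the regiochemical burden moves into A2, a tetrasubstituted pyrone that needs its own multistep synthesis. The sense of addition depends on the ester outweighing the lactone carbonyl in polarizing the diene. A1 carries three O-methyl groups and an ester, so the endgame is a hydride reduction followed by a triple Lewis-acid ether cleavage, which would convert the para-hydroxybenzyl alcohol of 16.
- Comparison: the chosen plan sets against the one-step ring A a fluoride-only endgame, commercial aldehydes 1 and 5, and the correct oxidation level of both arms from the start.

**Alternative 2:** The cuts are the C1–C and C6–C bonds to the two benzylic carbons. Aryne A5, tert-butyl isocyanide A6 and aldehyde A7 combine in one operation: A6 adds at the aryne carbon remote from the methoxy group, the aryl anion formed at C6 adds to A7, and the alkoxide closes on the nitrilium carbon to give iminolactone A4.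
- Merits: the step is more convergent than anything in the chosen plan, ring A is fully substituted from the outset, and the methoxy group next to the aryne gives dependable regiocontrol. Like the chosen plan, it ends in a ring whose diarylmethyl C–O bond is later reduced.
- Weak points: A5 requires an ortho-silyl aryl triflate carrying bromine and two methoxy groups, itself a multistep target. The C1 carbon arrives at the carboxylic oxidation level and must be hydrolysed and reduced by two levels beside two aryl bromides. Three methyl ethers again remain for a harsh final cleavage.
- Comparison: Alternative 2 is better in convergency and needs no late oxygenation. The chosen plan offers a shorter path to its cyclization substrate, no redox adjustment at C1, and silyl rather than methyl protection.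

**Alternative 3:** Ring A is cut at C3–C4 and C4–C5, so that C4 is supplied by carbon monoxide A10. A zerovalent palladium catalyst ionizes dienyl acetate A9, A10 inserts at the allyl terminus, and the resulting dienylketene closes onto the enol ether carbon; the phenol is isolated as aryl acetate A8.
- Merits: the C4 oxygen is created in the key step from a one-carbon feedstock, which the chosen plan cannot match. The two catechol oxygens emerge differentiated. The later bromination of ring A would be well directed, since C3 is the only open ortho position of the freed phenol and its para position is blocked.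
- Weak points: A8 has no bromine, because aryl bromides would not survive the catalyst, so both rings must be brominated afterwards with control of stoichiometry. A9 needs a geometry-defined synthesis and a pressure of A10. Ester reduction and two O-demethylations still follow.
- Comparison: the chosen plan carries both bromines in from bought aldehydes, so no halogenation selectivity is at stake, and it ends with a silyl removal instead of ether cleavage.

Key step: step 6

## Route

**Step 1**
Reactants: 1 3-bromo-4-hydroxybenzaldehyde
Product: 2 3-bromo-4-[(triisopropylsilyl)oxy]benzaldehyde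
Conditions: TIPSCl, imidazole, DMF, rt
Reagents that add atoms: triisopropylsilyl chloride, CC(C)[Si](Cl)(C(C)C)C(C)C
Why: Imidazole-promoted O-silylation of a phenol; the bulky triisopropylsilyl ether is chosen so that it resists the alkoxide of step 5 and the hydroxide of step 9 yet falls to fluoride at the end.

**Step 2**
Reactants: 2 3-bromo-4-[(triisopropylsilyl)oxy]benzaldehyde; 3 ethynylmagnesium bromide
Product: 4 rac-1-{3-bromo-4-[(triisopropylsilyl)oxy]phenyl}prop-2-yn-1-ol
Conditions: THF, −78 → 0 °C; sat. aq. NH4Cl
Reagents that add atoms: none
Why: Grignard 1,2-addition of an acetylide to an aryl aldehyde; the new carbinol centre forms as the racemate, which is acceptable because this carbon becomes CH2 in step 7.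

**Step 3**
Reactants: 5 4-bromofuran-2-carbaldehyde
Product: 6 (4-bromofuran-2-yl)methanol
Conditions: NaBH4, MeOH, 0 °C
Reagents that add atoms: none
Why: Borohydride reduction of an aldehyde; the furan C–Br bond is inert to NaBH4.

**Step 4**
Reactants: 6 (4-bromofuran-2-yl)methanol
Product: 7 4-bromo-2-(bromomethyl)furan
Conditions: PBr3, Et2O, 0 °C; dried solution used at once
Reagents that add atoms: phosphorus tribromide, BrP(Br)Br
Why: Conversion of a primary alcohol into the bromide through its phosphite ester; the ring bromine tempers the usual lability of furfuryl bromides, and the product is not stored.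

**Step 5**
Reactants: 4 rac-1-{3-bromo-4-[(triisopropylsilyl)oxy]phenyl}prop-2-yn-1-ol; 7 4-bromo-2-(bromomethyl)furan
Product: 8 rac-4-bromo-2-{[(1-{3-bromo-4-[(triisopropylsilyl)oxy]phenyl}prop-2-yn-1-yl)oxy]methyl}furan
Conditions: NaH, THF, 0 °C; then 7, Bu4NI (cat.), 0 °C → rt
Reagents that add atoms: none
Why: Williamson ether synthesis; NaH removes the hydroxyl proton well before the alkyne proton, the alkoxide displaces the activated primary furfuryl bromide, and low temperature with no excess base limits propargyl-to-allenyl isomerization.

**Step 6 (key step)**
Reactants: 8 rac-4-bromo-2-{[(1-{3-bromo-4-[(triisopropylsilyl)oxy]phenyl}prop-2-yn-1-yl)oxy]methyl}furan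
Product: 11 rac-6-bromo-3-{3-bromo-4-[(triisopropylsilyl)oxy]phenyl}-1,3-dihydroisobenzofuran-4-ol, via fused oxepine 9 (not isolated), via arene oxide 10 (not isolated)
Conditions: Ph3PAuNTf2 (5 mol %), CH2Cl2, rt
Reagents that add atoms: none
Why: Ph3PAuNTf2 (monovalent gold) binds the terminal alkyne and furan C2 attacks the internal alkyne carbon in a 5-exo-dig closure that forms the dihydrofuran ring and a cyclopropyl gold carbene. Opening of the cyclopropane together with the furan C2–O bond gives a carbonyl-conjugated gold carbene, whose carbonyl oxygen closes on the carbene carbon (the former alkyne terminus) to release the catalyst and oxepine 9. Ring A then closes by disrotatory 6π electrocyclization of 9 (oxepine to arene oxide valence isomerization) to 10, which joins the former alkyne terminus to the former furan C5. Opening of the epoxide at the former furan C5 and loss of the proton from the former alkyne terminus leave the hydroxyl beside the fusion carbon, as in 11. The closest known reaction type is the gold-catalysed furan-yne phenol synthesis of furfuryl propargyl ethers, which gives 1,3-dihydroisobenzofuran-4-ols. No lasting stereocentre is created: the epoxide carbons of 10 become aromatic and the racemic aryl-bearing carbon is untouched. The step needs chemoselective π-activation of the alkyne without heterolysis of the benzylic propargylic C–O bond, which the weakly Lewis-acidic phosphine gold cation at room temperature and the damped donor strength of the ortho-brominated silyloxyphenyl ring should secure. It also needs the epoxide to open in the stated sense; should part of it open the other way, the resulting phenol has its only free ortho position at the other former epoxide carbon, so steps 7 to 9 would in principle lead it toward the same catechol 15.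

**Step 7**
Reactants: 11 rac-6-bromo-3-{3-bromo-4-[(triisopropylsilyl)oxy]phenyl}-1,3-dihydroisobenzofuran-4-ol
Product: 12 5-bromo-2-{3-bromo-4-[(triisopropylsilyl)oxy]benzyl}-3-(hydroxymethyl)phenol
Conditions: Et3SiH, CF3CO2H, CH2Cl2, 0 °C; aq. NaHCO3/MeOH work-up
Reagents that add atoms: none
Why: Ionic hydrogenation of a benzylic ether: protonation and heterolysis at the diarylmethyl carbon give a cation stabilized by the ortho-hydroxyl of ring A and the para-silyloxy group of ring B, which the silane reduces irreversibly. The primary benzylic C–O bond, meta to the only hydroxyl of a brominated ring, should not ionize, and the stereocentre disappears.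

**Step 8**
Reactants: 12 5-bromo-2-{3-bromo-4-[(triisopropylsilyl)oxy]benzyl}-3-(hydroxymethyl)phenol
Product: 13 6-bromo-3-{3-bromo-4-[(triisopropylsilyl)oxy]benzyl}-2-hydroxy-4-(hydroxymethyl)benzaldehyde
Conditions: MgCl2, Et3N, (CH2O)n, THF, reflux; 1 M HCl
Reagents that add atoms: paraformaldehyde (reacts as formaldehyde), C=O
Why: Magnesium-mediated ortho-formylation of a phenol (Casiraghi–Skattebøl): the magnesium phenoxide delivers formaldehyde to the only free ortho position, C4, and the resulting salicyl alkoxide is oxidized by a second formaldehyde through hydride transfer. Extra MgCl2 and base accommodate the free primary alcohol, and ring B is shielded by its silyl ether.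

**Step 9**
Reactants: 13 6-bromo-3-{3-bromo-4-[(triisopropylsilyl)oxy]benzyl}-2-hydroxy-4-(hydroxymethyl)benzaldehyde
Product: 15 6-bromo-3-{3-bromo-4-[(triisopropylsilyl)oxy]benzyl}-4-(hydroxymethyl)benzene-1,2-diol, via aryl formate 14 (not isolated)
Conditions: 30% aq. H2O2, aq. NaOH, THF, 0 °C, Ar; then aq. NaH2PO4
Reagents that add atoms: hydrogen peroxide, OO
Why: Dakin oxidation of an ortho-hydroxybenzaldehyde: hydroperoxide adds to the aldehyde, the phenoxide-activated aryl group migrates to oxygen to give formate 14, and 14 is hydrolysed in the same flask. Cold, oxygen-free conditions protect the catechol, and any partial loss of the silyl ether here would only anticipate step 10.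

**Step 10**
Reactants: 15 6-bromo-3-{3-bromo-4-[(triisopropylsilyl)oxy]benzyl}-4-(hydroxymethyl)benzene-1,2-diol
Product: 16 6-bromo-3-(3-bromo-4-hydroxybenzyl)-4-(hydroxymethyl)benzene-1,2-diol
Conditions: Bu4NF, AcOH, THF, 0 °C, Ar
Reagents that add atoms: none
Why: Fluoride-induced cleavage of an aryl silyl ether, driven by the Si–F bond; the acetic acid buffer keeps catecholate and quinone methide formation in check.

## Compound list

1 | 3-bromo-4-hydroxybenzaldehyde | O=Cc1ccc(O)c(Br)c1 | starting material
2 | 3-bromo-4-[(triisopropylsilyl)oxy]benzaldehyde | O=Cc1ccc(O[Si](C(C)C)(C(C)C)C(C)C)c(Br)c1 | intermediate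
3 | ethynylmagnesium bromide | C#C[Mg]Br | starting material
4 | rac-1-{3-bromo-4-[(triisopropylsilyl)oxy]phenyl}prop-2-yn-1-ol | C#CC(O)c1ccc(O[Si](C(C)C)(C(C)C)C(C)C)c(Br)c1 | intermediate
5 | 4-bromofuran-2-carbaldehyde | O=Cc1cc(Br)co1 | starting material
6 | (4-bromofuran-2-yl)methanol | OCc1cc(Br)co1 | intermediate
7 | 4-bromo-2-(bromomethyl)furan | BrCc1cc(Br)co1 | intermediate
8 | rac-4-bromo-2-{[(1-{3-bromo-4-[(triisopropylsilyl)oxy]phenyl}prop-2-yn-1-yl)oxy]methyl}furan | C#CC(OCc1cc(Br)co1)c1ccc(O[Si](C(C)C)(C(C)C)C(C)C)c(Br)c1 | intermediate
9 | rac-7-bromo-3-{3-bromo-4-[(triisopropylsilyl)oxy]phenyl}-1,3-dihydrofuro[3,4-c]oxepine (oxepine fused to the dihydrofuran; ring oxygens at positions 2 and 5) | BrC1=COC=C2C(c3ccc(O[Si](C(C)C)(C(C)C)C(C)C)c(Br)c3)OCC2=C1 | intermediate (not isolated)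
10 | 6-bromo-3-{3-bromo-4-[(triisopropylsilyl)oxy]phenyl}-4,5-epoxy-1,3,4,5-tetrahydroisobenzofuran (arene oxide; racemic, cis-epoxide, mixture of diastereomers at C3) | BrC1=CC2=C(C(c3ccc(O[Si](C(C)C)(C(C)C)C(C)C)c(Br)c3)OC2)C2OC12 | intermediate (not isolated)
11 | rac-6-bromo-3-{3-bromo-4-[(triisopropylsilyl)oxy]phenyl}-1,3-dihydroisobenzofuran-4-ol | Oc1cc(Br)cc2c1C(c1ccc(O[Si](C(C)C)(C(C)C)C(C)C)c(Br)c1)OC2 | intermediate
12 | 5-bromo-2-{3-bromo-4-[(triisopropylsilyl)oxy]benzyl}-3-(hydroxymethyl)phenol | OCc1cc(Br)cc(O)c1Cc1ccc(O[Si](C(C)C)(C(C)C)C(C)C)c(Br)c1 | intermediate
13 | 6-bromo-3-{3-bromo-4-[(triisopropylsilyl)oxy]benzyl}-2-hydroxy-4-(hydroxymethyl)benzaldehyde | OCc1cc(Br)c(C=O)c(O)c1Cc1ccc(O[Si](C(C)C)(C(C)C)C(C)C)c(Br)c1 | intermediate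
14 | 6-bromo-3-{3-bromo-4-[(triisopropylsilyl)oxy]benzyl}-2-hydroxy-4-(hydroxymethyl)phenyl formate | O=COc1c(Br)cc(CO)c(Cc2ccc(O[Si](C(C)C)(C(C)C)C(C)C)c(Br)c2)c1O | intermediate (not isolated)
15 | 6-bromo-3-{3-bromo-4-[(triisopropylsilyl)oxy]benzyl}-4-(hydroxymethyl)benzene-1,2-diol | OCc1cc(Br)c(O)c(O)c1Cc1ccc(O[Si](C(C)C)(C(C)C)C(C)C)c(Br)c1 | intermediate
16 | 6-bromo-3-(3-bromo-4-hydroxybenzyl)-4-(hydroxymethyl)benzene-1,2-diol | OCc1cc(Br)c(O)c(O)c1Cc1ccc(O)c(Br)c1 | target

## Step count and least certain steps

Total: 10 steps. Longest linear sequence: 8 steps (steps 1, 2, 5, 6, 7, 8, 9, 10 from 1; equally steps 3 to 10 from 5).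

**Step 6 (key step).** The bromine lowers the nucleophilicity of the furan, so attack on the gold-bound alkyne may be slow. Two other processes could then consume the substrate: heterolysis of the benzylic propargylic C–O bond, and hydride transfer from the furfuryl CH2 group to the activated alkyne with fragmentation. The fallback replaces π-acid catalysis by cycloaddition and aromatization; it sets out from 8 and returns at 15.
- The alkyne of 8 is deprotonated with EtMgBr and formylated with DMF to give the ynal rac-4-[(4-bromofuran-2-yl)methoxy]-4-{3-bromo-4-[(triisopropylsilyl)oxy]phenyl}but-2-ynal F1.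
- On heating in toluene, the formyl-activated alkyne of F1 should undergo the intramolecular Diels–Alder reaction with the furan, forming the same two ring bonds (C6–C1 and C5–C4) in the oxygen-bridged cycloadduct 5-bromo-1-{3-bromo-4-[(triisopropylsilyl)oxy]phenyl}-1,6-dihydro-3H-3a,6-epoxyisobenzofuran-7-carbaldehyde F2.
- F2 opens at the bridgehead C–O bond next to the tether and aromatizes to the salicylaldehyde rac-6-bromo-3-{3-bromo-4-[(triisopropylsilyl)oxy]phenyl}-5-hydroxy-1,3-dihydroisobenzofuran-4-carbaldehyde F3. Here the furan oxygen sits on C4 of ring A and the formyl group marks C5.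
- Dakin oxidation of F3, through the formate rac-6-bromo-3-{3-bromo-4-[(triisopropylsilyl)oxy]phenyl}-5-hydroxy-1,3-dihydroisobenzofuran-4-yl formate F4, gives the catechol rac-6-bromo-3-{3-bromo-4-[(triisopropylsilyl)oxy]phenyl}-1,3-dihydroisobenzofuran-4,5-diol F5.
- Ionic hydrogenation of F5 (Et3SiH, CF3CO2H, low temperature, limited acid) opens the diarylmethyl C–O bond to give 15. This step carries the over-reduction risk that the main route avoids, because the C4 hydroxyl is now para to the primary benzylic carbon.

**Step 8.** The one free ortho position is flanked by bromine on an inductively deactivated ring, so the phenoxide may add formaldehyde sluggishly; the free primary alcohol also competes for magnesium and formaldehyde, so the reaction may stall or give formals. The fallback introduces the oxygen directly, at a stage where the alcohol is still masked; it sets out from 11 and returns at 15.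
- 2-Iodoxybenzoic acid in DMF should oxidize phenol 11 at its free ortho position to the ortho-quinone rac-6-bromo-3-{3-bromo-4-[(triisopropylsilyl)oxy]phenyl}-1,3-dihydroisobenzofuran-4,5-dione F6.
- F6 is reduced in the same flask with Na2S2O4 to the catechol phthalan F5 already described under step 6, which is opened to 15 by ionic hydrogenation as there.

**Step 5.** The furfuryl bromide 7 may polymerize before it is alkylated, and the alkoxide may cause propargyl-to-allenyl isomerization or silyl transfer. The fallback reverses the polarity of the ether formation; it sets out from 4 and 6 and returns at 8.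
- Catalytic FeCl3 in MeCN at rt should ionize the aryl-stabilized propargylic alcohol 4, and an excess of alcohol 6 captures the cation on oxygen (dehydrative propargylic etherification).
- Neither the bromide nor a base is needed, and no new compound arises (F0).

**Step 10.** Fluoride generates phenoxides on the finished molecule: the C4 phenoxide para to the hydroxymethyl group can expel hydroxide to a quinone methide, and the catecholate is oxidized by traces of air. The fallback moves desilylation to a stage with neither feature; it sets out from 13 and returns at 16.
- Bu4NF/AcOH converts 13 into 6-bromo-3-(3-bromo-4-hydroxybenzyl)-2-hydroxy-4-(hydroxymethyl)benzaldehyde F7.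
- Dakin oxidation of F7 under the conditions of step 9, through 6-bromo-3-(3-bromo-4-hydroxybenzyl)-2-hydroxy-4-(hydroxymethyl)phenyl formate F8, then gives 16 directly, so the catechol never meets fluoride.

## Further compounds

F1 | step 6 | rac-4-[(4-bromofuran-2-yl)methoxy]-4-{3-bromo-4-[(triisopropylsilyl)oxy]phenyl}but-2-ynal | O=CC#CC(OCc1cc(Br)co1)c1ccc(O[Si](C(C)C)(C(C)C)C(C)C)c(Br)c1
F2 | step 6 | 5-bromo-1-{3-bromo-4-[(triisopropylsilyl)oxy]phenyl}-1,6-dihydro-3H-3a,6-epoxyisobenzofuran-7-carbaldehyde (racemic, mixture of diastereomers) | O=CC1=C2C(c3ccc(O[Si](C(C)C)(C(C)C)C(C)C)c(Br)c3)OCC23OC1C(Br)=C3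
F3 | step 6 | rac-6-bromo-3-{3-bromo-4-[(triisopropylsilyl)oxy]phenyl}-5-hydroxy-1,3-dihydroisobenzofuran-4-carbaldehyde | O=Cc1c(O)c(Br)cc2c1C(c1ccc(O[Si](C(C)C)(C(C)C)C(C)C)c(Br)c1)OC2
F4 | step 6 | rac-6-bromo-3-{3-bromo-4-[(triisopropylsilyl)oxy]phenyl}-5-hydroxy-1,3-dihydroisobenzofuran-4-yl formate | O=COc1c(O)c(Br)cc2c1C(c1ccc(O[Si](C(C)C)(C(C)C)C(C)C)c(Br)c1)OC2
F5 | step 6 | rac-6-bromo-3-{3-bromo-4-[(triisopropylsilyl)oxy]phenyl}-1,3-dihydroisobenzofuran-4,5-diol | Oc1c(O)c(Br)cc2c1C(c1ccc(O[Si](C(C)C)(C(C)C)C(C)C)c(Br)c1)OC2
F6 | step 8 | rac-6-bromo-3-{3-bromo-4-[(triisopropylsilyl)oxy]phenyl}-1,3-dihydroisobenzofuran-4,5-dione | O=C1C(=O)C(Br)=CC2=C1C(c1ccc(O[Si](C(C)C)(C(C)C)C(C)C)c(Br)c1)OC2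
F0 | step 5 | none | none
F7 | step 10 | 6-bromo-3-(3-bromo-4-hydroxybenzyl)-2-hydroxy-4-(hydroxymethyl)benzaldehyde | OCc1cc(Br)c(C=O)c(O)c1Cc1ccc(O)c(Br)c1
F8 | step 10 | 6-bromo-3-(3-bromo-4-hydroxybenzyl)-2-hydroxy-4-(hydroxymethyl)phenyl formate | O=COc1c(Br)cc(CO)c(Cc2ccc(O)c(Br)c2)c1O
A1 | alternative 1 | methyl 5-bromo-2-(3-bromo-4-methoxybenzyl)-3,4-dimethoxybenzoate | COC(=O)c1cc(Br)c(OC)c(OC)c1Cc1ccc(OC)c(Br)c1
A2 | alternative 1 | methyl 3-bromo-6-(3-bromo-4-methoxybenzyl)-2-oxo-2H-pyran-5-carboxylate | COC(=O)C1=C(Cc2ccc(OC)c(Br)c2)OC(=O)C(Br)=C1
A3 | alternative 1 | 1,2-dimethoxy-1-(trimethylsilyloxy)ethene (alkene geometry not fixed) | COC=C(OC)O[Si](C)(C)C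
A4 | alternative 2 | (1Z)-5-bromo-3-(3-bromo-4-methoxyphenyl)-N-tert-butyl-6,7-dimethoxy-3H-isobenzofuran-1-imine (racemic at C3) | CC(C)(C)/N=C1\OC(c2ccc(OC)c(Br)c2)c2c1cc(Br)c(OC)c2OC
A5 | alternative 2 | 5-bromo-3,4-dimethoxybenzyne | COC1=C(OC)C(Br)=CC#C1
A6 | alternative 2 | tert-butyl isocyanide | CC(C)(C)[N+]#[C-]
A7 | alternative 2 | 3-bromo-4-methoxybenzaldehyde | COc1ccc(C=O)cc1Br
A8 | alternative 3 | methyl 4-acetoxy-3-methoxy-2-(4-methoxybenzyl)benzoate | COC(=O)c1ccc(OC(C)=O)c(OC)c1Cc1ccc(OC)cc1
A9 | alternative 3 | methyl 2-(2-acetoxyethylidene)-4-methoxy-3-(4-methoxybenzyl)but-3-enoate (alkene geometries not fixed) | CC(=O)OCC=C(C(=O)OC)C(Cc1ccc(OC)cc1)=COC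
A10 | alternative 3 | carbon monoxide | [C-]#[O+]
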